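5.70% of the charge could not be found in Sunday's flask at 4.00 d, counting starting material and target, and 7.90% could not be found in Wednesday's. I wanted the target at the end of three new flasks that differ in protic impurity.

common to all: starting material 0.12 M

| run | reagent | second substrate | protic impurity | remark | time |
|---|---|---|---|---|---|
| Sunday's | 1.1 equiv | 0.50 equiv | 0.14 M | run made earlier |  |
| Wednesday's | 1.1 equiv | 0.50 equiv | 0.61 M | run made earlier |  |
| elm | 1.10 equiv | 0.500 equiv | 0.120 M |  | 8.0 d |
| alder | 1.10 equiv | 0.500 equiv | 0.250 M |  | 8.0 d |
| maple | 1.10 equiv | 0.500 equiv | 0.500 M |  | 8.0 d |

| run | time / d | target / % | starting material / % |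
|---|---|---|---|
| Sunday's | 1.04 | 25.1 | 73.8 |
| Sunday's | 2.08 | 38.8 | 59.6 |
| Sunday's | 3.00 | 43.9 | 48.2 |
| Sunday's | 4.00 | 51.3 | 43.0 |
| Wednesday's | 0.333 | 11.1 | 89.8 |
| Wednesday's | 0.833 | 21.2 | 78.3 |
| Wednesday's | 1.67 | 34.0 | 63.4 |
| Wednesday's | 4.00 | 50.5 | 41.6 |

(each reading ± 1 percentage point)

- amount of target at the end, in percent of the starting material charged for elm, alder, maple, in this order
- how that number moves from the first to the last of them (falls, then rises / hardly changes / falls all the way / rises, then falls / rises all the way)

- the numbers in the tables scatter with a standard deviation of 1 percentage point
- "hardly changes" means that all values lie within two and a half points (for a concentration: within two and a half percent of the largest)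

I took starting material + reagent as the route to target, so the target at the end is the charge, minus the starting material left, minus what had leaked away. The two runs gave 0.0170 d⁻¹ as the leak, the mean share of the charge per day that left starting material without appearing as target; chemists call the accumulated amount the mass-balance deficit. A mean replaces a curve, so I tested it on Wednesday's reading at 1.67 d: it predicted 2.84% missing, and 2.60% was missing. Over 8.0 d the leak came to 13.6%.

Starting material stood at a mean of 42.3% at 4.00 d. With equal charges, the reciprocal of what is left climbs in a straight line, which gave 26.8% left at the end and 59.6% target. That equal charge was the weak link, since reagent stood at 1.10 equiv. With the excess counted, the logarithm of reagent over starting material is the straight line instead. Its slope gave a rate of 0.292 d⁻¹, then 25.7% left and 60.7% target. Sunday's and Wednesday's target at 4.00 d differed by 0.8 percentage points at a scatter of 1 point per reading, too little to read any effect of the impurity from two readings, so I put that figure on each flask. It was a rough figure: stretching the leak from 4.00 d to 8.0 d alone gave it a standard deviation of about 2 points.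

The forecast gave 59%, 59% and 59%, so hardly changes, and my figure stood higher: “All three runs lie inside the bracketed impurity range, so they should be essentially equal.”

Elm, alder and maple gave 61.0%, 62.7% and 63.8%: the target rises all the way.

    second substrate + protic impurity → quenched substrate (k = 0.244 M⁻¹ h⁻¹)
    starting material + target → side product (k = 0.0169 M⁻¹ h⁻¹)
    starting material + reagent → target (k = 0.102 M⁻¹ h⁻¹)
    second substrate + reagent → second product (k = 0.0725 M⁻¹ h⁻¹)

The leak of 0.0170 d⁻¹ had given 13.6% over 8.0 d; side product, each counted as two, stood at 14.4% in elm and 14.2% in maple. So the row moved through starting material left, 24.6% in elm and 22.0% in maple. The rise of 2.8 points from elm to maple went to 0 points without the step from second substrate + reagent, and likewise without the step from second substrate + protic impurity. Reagent and impurity compete for second substrate: at the end, second product stood at 0.0133 M in elm and 0.00418 M in maple.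

The earlier runs and the new flask come from a simulation with constants of no real substance, and the scatter is random.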